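## Analysis of the target

The target 14 is a 2-aryl-3-alkylchroman. Chroman numbering is used, with primed numbers for the aryl group on C2. Ring A (C4a–C5–C6–C7–C8–C8a) is an isovalerylphloroglucinol carrying 5-OH, 6-(3-methylbutanoyl), 7-OH and 8-H. Ring C is the dihydropyran O1–C2–C3–C4. Ring B (C1′–C6′) on C2 is a fully substituted 2′,4′,6′-trihydroxy-3′,5′-diformylphenyl group.

There are two contiguous stereocentres, C2 (R, aryl) and C3 (S, isopropyl). The SMILES places the aryl and isopropyl groups trans, and C3 has no heteroatom that could guide a reagent.

The O1–C8a=C4a–C4 array of rings A and C is the retron of an ortho-quinone methide. C2–C3, with ring B and its 2′/6′-OH on C2 and the isopropyl group on C3, is the retron of an (E)-ortho-hydroxystyrene. The strategy is built on these two features.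

Sensitive groups:
- five acidic phenols, two chelated aryl aldehydes and an aryl ketone;
- the benzylic aryl ether C2–O1, which can ionise because ring B has OH groups ortho and para to C1′;
- the nucleophilic C8–H of ring A.

Three things make the synthesis hard:
- C4a is flanked by two oxygens, O1 and O5, and only O1 (para to the acyl group) may be in ring C. Any closure of an O–C2 bond is regiochemically ambiguous unless O5 is blocked.
- Both stereocentres must be set with absolute control in a molecule with almost no handles.
- The two formyl groups cannot be introduced late, because C8–H of ring A would be formylated as well.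

## Retrosynthetic reasoning

**14 ⇒ 13.** The last operation only uncovers O5–H and O7–H, so 14 is traced back to its bis(methoxymethyl) ether 13. These two ethers do not shield the phenols from reagents; they decide which oxygen enters ring C. With O5 and O7 blocked, only the oxygen para to the acyl group can act as the quinone methide oxygen. Because both oxygens ortho to the ketone are blocked, the ring-A building block is also symmetric. Ring B stays unprotected, because its ortho-hydroxyl groups are needed by the catalyst of the key step.

**13 ⇒ 6 + 11 (through 12).** Ring C is cut at C3–C4 and C2–O1, the two bonds of an inverse-electron-demand hetero-Diels–Alder reaction. This cut is chosen because: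
- it separates the molecule into its two phloroglucinol halves, the most convergent division available;
- it removes ring C and both stereocentres in one operation;
- it mirrors the presumed biogenesis (quinone methide of ring A plus the isopentenyl side chain of a diformylphloroglucinol).

The diene is the ortho-quinone methide 12, released from the salicylic alcohol 6 by a chiral Brønsted acid. The dienophile is the (E)-ortho-hydroxystyrene 11. The forward reaction must add the nucleophilic alkene carbon of 11 to the methylene of 12 and close O1 onto the benzylic carbon. The E geometry translates into the trans relationship, and the catalyst must select one alkene face to give (2R,3S).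

**11 ⇒ 9 ⇒ 8 ⇒ 7.** The alkene of 11 is traced to the benzylic carbinol 9 by dehydration. 9 is cut between the carbinol carbon and the isobutyl CH2, so that it arises from addition of an isobutyl nucleophile to one aldehyde of the C3-symmetric trialdehyde 8. 8 is the tris(methoxymethyl) ether of commercial 7. The gain is that ring B, with both formyl groups and all three oxygens, is bought complete. The three aldehydes are equivalent, so there is no regiochemical question, only mono- versus bis-addition. Acid then removes the three acetals and dehydrates in the same pot, through the ortho-hydroxybenzylic alcohol 10.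

**6 ⇒ 4 ⇒ 3 ⇒ 2 ⇒ 1.** The hydroxymethyl carbon (the future C4) is cut from the ring. It is introduced ortho to the only free phenol of 4 by a boronate-templated ortho-hydroxymethylation through 5. 4 is symmetric, so either ortho position gives the same product. 4 comes from commercial 1 by a short protecting-group sequence that exploits the one inherent difference among its phenols. The para-OH is the only one that is neither chelated nor hindered, so it is silylated first (2). The two ortho-phenols are then capped (3), and the silyl group is removed (4).

## Alternatives that were turned down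

**Alternative 1:** the textbook flavonoid route.
- Disconnection: O1–C2 (oxa-Michael) and the C2–C3 bond as the enone of a chalcone.
- Forward key step: Claisen–Schmidt condensation of a ring-A acetophenone with a ring-B benzaldehyde to chalcone A1, then 6-endo oxa-Michael closure to flavanone A2. This would be followed by C3 isopropylation, C4 deoxygenation, double formylation of ring B and deprotection.
- Turned down because:
  - the isopropyl group would have to be put on C3 of A2 by alkylating an enolate with a secondary halide, and that enolate opens by E1cB loss of the O1 phenoxide back to A1;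
  - the C4 carbonyl must be removed beside the isovaleryl ketone with no chemoselective handle;
  - C2 of a flavanone racemises through the same ring opening, and nothing controls C3;
  - ring B cannot carry its aldehydes through the aldol step, and a late double formylation also attacks C8 of ring A;
  - the O1/O5 ambiguity remains;
  - the step count is well above twelve.

**Alternative 2:** formal [3+3] annulation, then reduction.
- Disconnection: C4–C4a and O1–C2.
- Forward key step: Knoevenagel-type condensation of 1 with enal A3 and oxa-6π electrocyclisation to the 2H-chromene A4, then hydrogenation of C3=C4.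
- Turned down because:
  - hydrogen is delivered to the face of A4 opposite the C2 aryl group, which gives the 2,3-cis isomer, not the trans target;
  - A4 racemises by reversible electrocyclic ring opening, so an asymmetric electrocyclisation would not hold its configuration;
  - A3 has three aldehydes competing in the condensation;
  - both oxygens flanking C4a of 1 can close;
  - hydrogenation would run beside two formyl groups.

**Alternative 3:** aryl ether formation at O1–C8a.
- Disconnection: O1–C8a.
- Forward key step: intramolecular copper- or palladium-catalysed C–O coupling of bromo alcohol A5. Its centres would come from an auxiliary-controlled benzylation (C3) and a Felkin-controlled addition of a ring-B aryl metal to the derived aldehyde (C2).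
- This alternative does solve the O1/O5 problem through the position of the bromine. It was turned down because:
  - the two centres are made one at a time in a linear sequence with auxiliary and redox steps;
  - a ring-B aryl metal cannot carry formyl groups, so formylation comes late and competes at C8;
  - the secondary benzylic alkoxide on the metal is prone to β-hydride elimination to the ketone, and reductive elimination at a hexasubstituted arene is slow;
  - the benzylic alcohol on a 2,4,6-trioxygenated ring ionises easily, which erodes C2;
  - the count is fourteen steps or more.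

Key step: step 8

Assumption: 1 and 7 are taken as catalogue compounds. Which enantiomer of the phosphoric acid favours the (2R,3S) product cannot be predicted with confidence for this substrate pair, so the (R)-acid is written and its mirror image is to be used if the opposite sense is found.

## Route

Step 1
Reactants: 1 3-methyl-1-(2,4,6-trihydroxyphenyl)butan-1-one
Product: 2 1-[2,6-dihydroxy-4-(triisopropylsilyloxy)phenyl]-3-methylbutan-1-one
Conditions: i-Pr3SiCl (1.05 equiv), imidazole (2.2 equiv), DMF, 0 °C
Reagents that add atoms: triisopropylsilyl chloride, CC(C)[Si](Cl)(C(C)C)C(C)C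
Why: Imidazole-mediated silylation of a phenol; the 4-OH is the most acidic and the only one that is neither hydrogen-bonded to the ketone nor flanked by the acyl group, so the bulky silyl chloride should take it selectively.

Step 2
Reactants: 2 1-[2,6-dihydroxy-4-(triisopropylsilyloxy)phenyl]-3-methylbutan-1-one
Product: 3 1-[2,6-bis(methoxymethoxy)-4-(triisopropylsilyloxy)phenyl]-3-methylbutan-1-one
Conditions: NaH (2.3 equiv), MOMCl (2.4 equiv), DMF, 0 °C to rt
Reagents that add atoms: chloromethyl methyl ether, COCCl
Why: Williamson-type O-alkylation of the two ortho-phenols; forming the sodium phenoxides breaks the hydrogen bond to the ketone, both phenols are deprotonated before the ketone α-CH2, and the aryl silyl ether should survive NaH at 0 °C.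

Step 3
Reactants: 3 1-[2,6-bis(methoxymethoxy)-4-(triisopropylsilyloxy)phenyl]-3-methylbutan-1-one
Product: 4 1-[4-hydroxy-2,6-bis(methoxymethoxy)phenyl]-3-methylbutan-1-one
Conditions: Bu4NF (1.1 equiv), AcOH (1.1 equiv), THF, 0 °C
Reagents that add atoms: none
Why: Fluoride-induced cleavage of an aryl silyl ether, buffered so that the liberated para-acylphenoxide is protonated at once; the acetals are inert to fluoride, and the product is symmetric, so its two positions ortho to the free phenol are equivalent.

Step 4
Reactants: 4 1-[4-hydroxy-2,6-bis(methoxymethoxy)phenyl]-3-methylbutan-1-one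
Product: 6 1-[4-hydroxy-3-(hydroxymethyl)-2,6-bis(methoxymethoxy)phenyl]-3-methylbutan-1-one, via benzodioxaborin 5 (not isolated)
Conditions: PhB(OH)2 (1.1 equiv), (CH2O)n (3 equiv), EtCO2H (0.2 equiv), toluene, 90 °C, Dean–Stark; then propane-1,3-diol (3 equiv), THF, rt
Reagents that add atoms: formaldehyde (as paraformaldehyde), C=O
Why: Boronate-templated ortho-hydroxymethylation of a phenol (Nagata reaction): the aryl phenylboronate formed at the only free OH delivers formaldehyde to the adjacent carbon and is locked as 5, which should prevent a second hydroxymethylation and diarylmethane formation. Transesterification with the diol releases 6 under neutral conditions; 6 is to be used without long storage.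

Step 5
Reactants: 7 2,4,6-trihydroxybenzene-1,3,5-tricarbaldehyde
Product: 8 2,4,6-tris(methoxymethoxy)benzene-1,3,5-tricarbaldehyde
Conditions: MOMCl (3.6 equiv), i-Pr2NEt (4.5 equiv), DMF, 0 °C to rt
Reagents that add atoms: chloromethyl methyl ether, COCCl
Why: O-Alkylation of vinylogous acids; the three phenols of 7 are acidic enough for an amine base, there is no free ring carbon for C-alkylation, and capping them restores normal electrophilicity to the aldehydes for step 6.

Step 6
Reactants: 8 2,4,6-tris(methoxymethoxy)benzene-1,3,5-tricarbaldehyde
Product: 9 rac-5-(1-hydroxy-3-methylbutyl)-2,4,6-tris(methoxymethoxy)benzene-1,3-dicarbaldehyde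
Conditions: i-BuMgBr (0.9 equiv), LaCl3·2LiCl (0.3 equiv), THF, −78 °C; then H2O/aq. NH4Cl
Reagents that add atoms: isobutylmagnesium bromide, CC(C)C[Mg]Br
Why: 1,2-Addition of a Grignard reagent to an aryl aldehyde, with the lanthanum salt as Lewis acid to favour addition over β-hydride reduction. The three aldehydes are equivalent, so a deficit of reagent should give mainly the mono-adduct, with unreacted 8 recovered. The new carbinol centre is racemic and is erased in step 7.

Step 7
Reactants: 9 rac-5-(1-hydroxy-3-methylbutyl)-2,4,6-tris(methoxymethoxy)benzene-1,3-dicarbaldehyde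
Product: 11 2,4,6-trihydroxy-5-[(1E)-3-methylbut-1-en-1-yl]benzene-1,3-dicarbaldehyde, via triol carbinol 10 (not isolated)
Conditions: TsOH·H2O (0.3 equiv), MeCN–H2O (10:1), 0.02 M, 60 °C
Reagents that add atoms: none
Why: Acetal hydrolysis of aryl MOM ethers flanked by formyl groups, followed by E1 dehydration of the ortho-hydroxybenzylic alcohol 10 through its protonated quinone methide. Loss of the proton from the side-chain CH2 gives the conjugated alkene, and the E isomer should result under thermodynamic control because the Z isomer forces the isopropyl group against an ortho-hydroxyl.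

Step 8
Reactants: 6 1-[4-hydroxy-3-(hydroxymethyl)-2,6-bis(methoxymethoxy)phenyl]-3-methylbutan-1-one; 11 2,4,6-trihydroxy-5-[(1E)-3-methylbut-1-en-1-yl]benzene-1,3-dicarbaldehyde
Product: 13 5-[(2R,3S)-5,7-bis(methoxymethoxy)-6-(3-methylbutanoyl)-3-(propan-2-yl)-3,4-dihydro-2H-chromen-2-yl]-2,4,6-trihydroxybenzene-1,3-dicarbaldehyde, via quinone methide 12 (not isolated)
Conditions: (R)-3,3′-bis(2,4,6-triisopropylphenyl)-1,1′-binaphthyl-2,2′-diyl hydrogen phosphate (10 mol %), 3 Å MS, CH2Cl2, −30 °C; 6 (1.3 equiv) added slowly to 11
Reagents that add atoms: none
Why: The phosphoric acid dehydrates 6 to the ortho-quinone methide 12 and keeps it hydrogen-bonded through P–OH···O=C, while its phosphoryl oxygen binds a 2′/6′-hydroxyl of 11, so one catalyst molecule holds diene and dienophile in a chiral pocket. The bond-forming event is an inverse-electron-demand oxa-[4+2] cycloaddition (hetero-Diels–Alder); the closest known reaction type is the chiral phosphoric acid-catalysed cycloaddition of quinone methides from ortho-hydroxybenzyl alcohols with ortho-hydroxystyrenes. Ring C is closed by this intermolecular [4+2] mode (4π unit O1=C8a–C4a=C4 of 12, 2π unit C2=C3 of 11), which forms C3–C4 and C2–O1 in one operation, with C–C bond formation running ahead of C–O bond formation. The orientation follows from polarity: the nucleophilic alkene carbon bearing the isopropyl group attacks the methylene of 12, and O1 closes onto the benzylic carbon, where ring B stabilises the developing positive charge. The trans relationship of C2 and C3 follows from suprafacial addition to the E alkene; because C4 is unsubstituted there is no endo/exo question. The absolute configuration of both centres is set together by the catalyst, which selects the alkene face (C3 in the C–C bond-forming event, C2 through the alkene geometry). Only O1 can close the ring because O5 and O7 are MOM ethers, ring B has no free ring carbon to be alkylated, and slow addition of 6 at low temperature should hold back self-alkylation of 6 by 12 at its free ring C–H.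

Step 9
Reactants: 13 5-[(2R,3S)-5,7-bis(methoxymethoxy)-6-(3-methylbutanoyl)-3-(propan-2-yl)-3,4-dihydro-2H-chromen-2-yl]-2,4,6-trihydroxybenzene-1,3-dicarbaldehyde
Product: 14 5-[(2R,3S)-5,7-dihydroxy-6-(3-methylbutanoyl)-3-(propan-2-yl)-3,4-dihydro-2H-chromen-2-yl]-2,4,6-trihydroxybenzene-1,3-dicarbaldehyde
Conditions: HCl (0.5 M in MeOH), MeOH–THF (2:1), 0 °C to rt
Reagents that add atoms: none
Why: Acid-catalysed transacetalisation of MOM ethers; both are ortho to the ketone and are therefore the most labile kind of aryl MOM ether, so dilute acid at or below room temperature should suffice and should leave the C2–O1 benzylic ether and both stereocentres untouched. The formaldehyde unit is carried off as its dimethyl acetal, away from C8–H.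

## Compound list

1 | 3-methyl-1-(2,4,6-trihydroxyphenyl)butan-1-one | CC(C)CC(=O)c1c(O)cc(O)cc1O | starting material
2 | 1-[2,6-dihydroxy-4-(triisopropylsilyloxy)phenyl]-3-methylbutan-1-one | CC(C)CC(=O)c1c(O)cc(O[Si](C(C)C)(C(C)C)C(C)C)cc1O | intermediate
3 | 1-[2,6-bis(methoxymethoxy)-4-(triisopropylsilyloxy)phenyl]-3-methylbutan-1-one | CC(C)CC(=O)c1c(OCOC)cc(O[Si](C(C)C)(C(C)C)C(C)C)cc1OCOC | intermediate
4 | 1-[4-hydroxy-2,6-bis(methoxymethoxy)phenyl]-3-methylbutan-1-one | CC(C)CC(=O)c1c(OCOC)cc(O)cc1OCOC | intermediate
5 | 1-[5,7-bis(methoxymethoxy)-2-phenyl-4H-1,3,2-benzodioxaborinin-6-yl]-3-methylbutan-1-one | CC(C)CC(=O)c1c(OCOC)cc2OB(c3ccccc3)OCc2c1OCOC | intermediate (not isolated)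
6 | 1-[4-hydroxy-3-(hydroxymethyl)-2,6-bis(methoxymethoxy)phenyl]-3-methylbutan-1-one | CC(C)CC(=O)c1c(OCOC)cc(O)c(CO)c1OCOC | intermediate
7 | 2,4,6-trihydroxybenzene-1,3,5-tricarbaldehyde | O=Cc1c(O)c(C=O)c(O)c(C=O)c1O | starting material
8 | 2,4,6-tris(methoxymethoxy)benzene-1,3,5-tricarbaldehyde | O=Cc1c(OCOC)c(C=O)c(OCOC)c(C=O)c1OCOC | intermediate
9 | rac-5-(1-hydroxy-3-methylbutyl)-2,4,6-tris(methoxymethoxy)benzene-1,3-dicarbaldehyde (racemic) | CC(C)CC(O)c1c(OCOC)c(C=O)c(OCOC)c(C=O)c1OCOC | intermediate
10 | rac-2,4,6-trihydroxy-5-(1-hydroxy-3-methylbutyl)benzene-1,3-dicarbaldehyde (racemic) | CC(C)CC(O)c1c(O)c(C=O)c(O)c(C=O)c1O | intermediate (not isolated)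
11 | 2,4,6-trihydroxy-5-[(1E)-3-methylbut-1-en-1-yl]benzene-1,3-dicarbaldehyde | CC(C)/C=C/c1c(O)c(C=O)c(O)c(C=O)c1O | intermediate
12 | 3,5-bis(methoxymethoxy)-4-(3-methylbutanoyl)-6-methylidenecyclohexa-2,4-dien-1-one | C=C1C(=O)C=C(OCOC)C(C(=O)CC(C)C)=C1OCOC | intermediate (not isolated)
13 | 5-[(2R,3S)-5,7-bis(methoxymethoxy)-6-(3-methylbutanoyl)-3-(propan-2-yl)-3,4-dihydro-2H-chromen-2-yl]-2,4,6-trihydroxybenzene-1,3-dicarbaldehyde | CC(C)CC(=O)c1c(OCOC)cc2c(c1OCOC)C[C@@H](C(C)C)[C@H](c1c(O)c(C=O)c(O)c(C=O)c1O)O2 | intermediate
14 | 5-[(2R,3S)-5,7-dihydroxy-6-(3-methylbutanoyl)-3-(propan-2-yl)-3,4-dihydro-2H-chromen-2-yl]-2,4,6-trihydroxybenzene-1,3-dicarbaldehyde | CC(C)CC(=O)c1c(O)cc2c(c1O)C[C@@H](C(C)C)[C@H](c1c(O)c(C=O)c(O)c(C=O)c1O)O2 | target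

## Step count and risk

Total step count: 9. Longest linear sequence: 6 steps (steps 1, 2, 3, 4, 8, 9); steps 5–7 form the second branch.

Least certain steps:

**Step 8 (key step).** Three processes may go wrong.
- Facial discrimination may be insufficient. The electrophilic carbon of 12 is an unsubstituted methylene, so all asymmetric induction must come from how the catalyst holds the alkene of 11. In addition, the acidic phenols of 11 may catalyse a racemic background reaction.
- 6 may oligomerise, with 12 alkylating the free ring C–H of another molecule of 6.
- The cycloaddition may be slow, because the two formyl groups lower the nucleophilicity of the alkene.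

Fallback: set C3 first by enamine catalysis and attach ring B afterwards. It sets out from 6 and comes back at 13.
- 6 is treated with 3-methylbutanal, (S)-2-[diphenyl(trimethylsilyloxy)methyl]pyrrolidine (or its enantiomer, whichever gives the 3S centre) and benzoic acid. The enamine adds to 12 formed in situ, with the catalyst shielding one enamine face, and the aldehyde is trapped by the phenol as the lactol 1-[(3S)-2-hydroxy-5,7-bis(methoxymethoxy)-3-(propan-2-yl)-3,4-dihydro-2H-chromen-6-yl]-3-methylbutan-1-one F1.
- F1 is then coupled with commercial 2,4,6-trihydroxybenzene-1,3-dicarbaldehyde under diphenyl phosphate catalysis. The cyclic oxocarbenium ion at C2 is attacked by the one free ring carbon of the dialdehyde (Friedel–Crafts-type C-arylation of a lactol), trans to the C3 isopropyl group, which gives 13.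
- O1 is already in the ring before ring B arrives, so the regiochemistry is fixed.

**Step 7.** The liberated ortho-hydroxybenzylic alcohol ionises readily. The transient ring-B quinone methide may be intercepted by product 11 (hetero-Diels–Alder dimerisation) or by the released formaldehyde before it tautomerises to the alkene.

Fallback: dehydrate before deprotecting. It sets out from 9 and comes back at 11.
- 9 is dehydrated by syn-elimination with the Burgess reagent (toluene, 60 °C), with the phenols still protected, to 2,4,6-tris(methoxymethoxy)-5-[(1E)-3-methylbut-1-en-1-yl]benzene-1,3-dicarbaldehyde F2.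
- The acetals of F2 are then hydrolysed at room temperature (TsOH·H2O, MeCN–H2O), where no benzylic alcohol is left to ionise, to give 11.

**Step 6.** Over-addition to a second aldehyde and β-hydride transfer from the isobutyl Grignard reagent (reduction instead of addition) may both lower the return of the mono-adduct.

Fallback: olefinate instead of adding and eliminating. It sets out from 8 and comes back at 11.
- Wittig reaction of 8 with the ylide made from isobutyltriphenylphosphonium bromide and KN(SiMe3)2 (0.9 equiv, THF, −78 °C) cannot reduce the aldehyde. It should give mainly the Z alkene 2,4,6-tris(methoxymethoxy)-5-[(1Z)-3-methylbut-1-en-1-yl]benzene-1,3-dicarbaldehyde F3.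
- The acid treatment of step 7 then removes the acetals and equilibrates the alkene to E through reversible protonation at the side-chain carbon remote from the ring, giving 11.

**Step 4.** The MOM ethers ortho to the ketone may be lost under the warm carboxylic acid-catalysed conditions, and the trioxygenated benzylic alcohol may ionise and condense during release from the boronate.

Fallback: reach the same alcohol through the aldehyde under basic conditions. It sets out from 4 and comes back at 6.
- Magnesium-mediated ortho-formylation (MgCl2, Et3N, paraformaldehyde, MeCN, reflux) gives 2-hydroxy-4,6-bis(methoxymethoxy)-5-(3-methylbutanoyl)benzaldehyde F4.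
- NaBH4 (MeOH–THF, −20 °C) reduces the aldehyde in preference to the hindered, di-ortho-substituted ketone and gives 6 immediately before use.

## Further compounds

F1 | step 8 | 1-[(3S)-2-hydroxy-5,7-bis(methoxymethoxy)-3-(propan-2-yl)-3,4-dihydro-2H-chromen-6-yl]-3-methylbutan-1-one | CC(C)CC(=O)c1c(OCOC)cc2c(c1OCOC)C[C@@H](C(C)C)C(O)O2
F2 | step 7 | 2,4,6-tris(methoxymethoxy)-5-[(1E)-3-methylbut-1-en-1-yl]benzene-1,3-dicarbaldehyde | CC(C)/C=C/c1c(OCOC)c(C=O)c(OCOC)c(C=O)c1OCOC
F3 | step 6 | 2,4,6-tris(methoxymethoxy)-5-[(1Z)-3-methylbut-1-en-1-yl]benzene-1,3-dicarbaldehyde | CC(C)/C=C\c1c(OCOC)c(C=O)c(OCOC)c(C=O)c1OCOC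
F4 | step 4 | 2-hydroxy-4,6-bis(methoxymethoxy)-5-(3-methylbutanoyl)benzaldehyde | CC(C)CC(=O)c1c(OCOC)cc(O)c(C=O)c1OCOC
A1 | alternative 1 | (2E)-1-[6-hydroxy-2,4-bis(methoxymethoxy)-3-(3-methylbutanoyl)phenyl]-3-[2,4,6-tris(methoxymethoxy)phenyl]prop-2-en-1-one | CC(C)CC(=O)c1c(OCOC)cc(O)c(C(=O)/C=C/c2c(OCOC)cc(OCOC)cc2OCOC)c1OCOC
A2 | alternative 1 | rac-5,7-bis(methoxymethoxy)-6-(3-methylbutanoyl)-2-[2,4,6-tris(methoxymethoxy)phenyl]-2,3-dihydro-4H-chromen-4-one | CC(C)CC(=O)c1c(OCOC)cc2OC(c3c(OCOC)cc(OCOC)cc3OCOC)CC(=O)c2c1OCOC
A3 | alternative 2 | (2E)-3-(3,5-diformyl-2,4,6-trihydroxyphenyl)-2-(propan-2-yl)prop-2-enal | CC(C)/C(C=O)=C\c1c(O)c(C=O)c(O)c(C=O)c1O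
A4 | alternative 2 | rac-5-[5,7-dihydroxy-6-(3-methylbutanoyl)-3-(propan-2-yl)-2H-chromen-2-yl]-2,4,6-trihydroxybenzene-1,3-dicarbaldehyde | CC(C)CC(=O)c1c(O)cc2OC(c3c(O)c(C=O)c(O)c(C=O)c3O)C(C(C)C)=Cc2c1O
A5 | alternative 3 | (1R,2S)-2-{[2-bromo-4,6-bis(methoxymethoxy)-5-(3-methylbutanoyl)phenyl]methyl}-3-methyl-1-[2,4,6-tris(methoxymethoxy)phenyl]butan-1-ol | CC(C)CC(=O)c1c(OCOC)cc(Br)c(c1OCOC)C[C@@H](C(C)C)[C@H](c1c(OCOC)cc(OCOC)cc1OCOC)O
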